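## Structural features

The target is a (2S)-flavanone: a chroman-4-one whose ring C (O1, C2, C3, C4, C4a, C8a) is fused to benzene ring A along the C4a–C8a bond and carries ring B on C2. Ring A bears hydroxyls on C5, C7 and C8 and leaves only C6 as C–H, with the C5 hydroxyl hydrogen-bonded to the C4 carbonyl; ring B is a 4-hydroxyphenyl group with a 3-methylbut-3-en-1-yl chain ortho to its hydroxyl. C2 is the only stereocentre, so no stereocentres stand next to each other; it is benzylic, carries O1 and lies β to the ketone. Enolisation at C3 can therefore expel O1 in a retro-oxa-Michael opening to an achiral chalcone, so that base, heat or a good leaving group at O1 would erase the configuration and could also interchange the 5,7,8- and 5,6,7-oxygenation patterns on reclosure. The 1,1-disubstituted alkene is the second fragile group: acid protonates it to a tertiary cation that the neighbouring phenol traps as a 2,2-dimethylchroman, and it rules out hydrogenolysis and peracids. The fully deprotected ring A is a hydroxyhydroquinone and oxidises in air. The real difficulty is to bond ring A to both O1 and C4 without disturbing C2, and to place three oxygens on ring A under conditions the alkene survives. The key step exploits the ortho relationship on ring A between C8a, which holds O1, and C4a, which holds the carbonyl carbon C4: with the C5 oxygen as the neighbour of C4a, these two ring carbons can be generated as the triple bond of an aryne that this oxygen polarises, while C8, para to C5, stays C–H and is oxygenated later.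

## Logic of the disconnections

23 to 22: only the two O–CH2 acetal bonds at the C7 and C4' oxygens are cut. This makes the last step a pure deprotection, and the gain is that the air-sensitive trihydroxy ring A appears only at the very end. The demand is a cleavage that neither protonates the alkene nor opens ring C.

22 to 20 (through 21): the C8–O bond is cut. C8 is para to the C5 hydroxyl, and in 20 that hydroxyl is the only free phenol, so a para-selective phenol oxidation can reach C8 and nothing else. Removing the C8 oxygen simplifies ring A to the phloroglucinol pattern and leaves a single oxygen to steer the aryne addition. The demand is that a chelated phenol be oxidised and that 21 be reduced before ring C can open.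

20 to 19: the O5–CH2 acetal bond is cut. Only this acetal oxygen can chelate a Lewis acid together with the C4 carbonyl, so it can be released alone. The gain is that all three phenols carry the same protecting group up to this point. The demand is that the Lewis acid discriminate the chelating acetal from the other two.

19 to 16 and 9 (through 17 and 18): the O1–C8a and C4–C4a bonds are cut. Both are bonds from ring A to ring C at adjacent carbons, so one aryne can receive the oxygen nucleophile and then the acyl electrophile. The gain is full convergence: ring A and the chiral three-carbon chain carrying ring B are made separately, and the C2–O bond is brought in intact. The demand is regioselective addition to an unsymmetrical aryne and acylation of the aryl anion faster than its protonation.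

16 to 15: the C–H bond at the carbinol carbon is cut. The stereocentre then comes from a catalyst-controlled reduction, and the precursor becomes an achiral β-keto ester. The demand is chemoselectivity for the ketone over the alkene and the ester, and high facial selectivity.

15 to 14: the bond between the methylene carbon and the ester carbonyl (the future C3–C4 bond) is cut. A methyl ketone is a more reliable donor in a Claisen condensation than an aldehyde is in a one-step homologation, which is why this branch starts from 10 and not from the corresponding aldehyde. The gain is a simple acetophenone as precursor. The demand is clean mono-acylation of the ketone enolate.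

14 to 11 and 12 (through 13): the bond between ring B and the side-chain CH2 is cut. The whole unsaturated chain then comes from a commercial bromide in one sp2–sp3 coupling. The demand is an organometallic that tolerates the ketone and does not isomerise the alkene.

11 to 10: an O–CH2 acetal bond is cut, because the free phenol would quench the organozinc and later the aryl anion. The gain is a commercial bromophenol ketone. The demand is only an O-alkylation of an acidic phenol.

9 to 7 (through 8): the O–S bond of the triflate and the carbamate C–O bond are cut. The carbamate that directed the silylation is exchanged for the leaving group in one flask, which saves an isolation. The demand is that the aryl–silicon bond survive the carbamate cleavage.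

7 to 3 (through 4, 5 and 6): the aryl C–Si bond is cut. The carbamate is the strongest directing group on the ring and places silicon next to the future triflate. The gain is a symmetrical precursor. The demand is metalation between the carbamate and one acetal, not between the two acetals.

3 to 2 to 1: the carbamate O–C bond and two O–CH2 bonds are cut, reaching a symmetrical commodity triphenol. The gain is the cheapest possible source of ring A. The demand is acceptance of a statistical double protection in the first step.

## Other disconnections considered

Alternative 1: The cut is the C4a–C5 bond, with ring A unfolded into a polyketide-like chain whose far end is masked as a dioxinone. In the forward step (2S)-6-[(2,2-dimethyl-4-oxo-4H-1,3-dioxin-6-yl)(methoxymethoxy)methyl]-2-[4-(methoxymethoxy)-3-(3-methylbut-3-en-1-yl)phenyl]-2,3-dihydro-4H-pyran-4-one A2 would be heated. Cycloreversion of the dioxinone would give an acylketene, enolisation toward C8 a dienylketene, and 6π closure followed by tautomerisation the resorcinol ring of (2S)-5,7-dihydroxy-8-(methoxymethoxy)-2-[4-(methoxymethoxy)-3-(3-methylbut-3-en-1-yl)phenyl]chroman-4-one A1.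
- In its favour: the three ring A oxygens of A1 are fixed by the connectivity of A2, so there is no regiochemical question and no late oxidation. The conditions are neutral and thermal. A1 is one deprotection from the target.
- Against it here: A2 is a sensitive vinylogous ester that would have to be built linearly on the chiral dihydropyranone. At the temperature of ketene release the 2-aryl-dihydropyranone ring of A2 may open and lose C2. The acylketene can be intercepted by the enol hydroxyl or dimerise before the required geometry is reached.
- Comparison: on regiocontrol of the oxygen pattern and on the length of the end game after A1 this plan is better than the chosen one. On precedent the two are equal, since neither ring closure is documented on this substrate class. On convergence and on the number of steps before the key step the chosen plan should be better, because A2 has no short convergent assembly.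

Alternative 2: The cut removes C5–C6, C7–C8 and C8–C8a, so that ring A is assembled from a carbene carbon, an alkyne and carbon monoxide. In the forward step the zerovalent chromium carbene complex pentacarbonyl{methoxy[(2S,4-cis)-4-(tert-butyldimethylsilyloxy)-2-[4-(methoxymethoxy)-3-(3-methylbut-3-en-1-yl)phenyl]-3,4-dihydro-2H-pyran-5-yl]methylidene}chromium A4 would react with (triisopropylsilyloxy)ethyne A5. Alkyne insertion, CO insertion and electrocyclisation would give (2S,4-cis)-4-(tert-butyldimethylsilyloxy)-5-methoxy-2-[4-(methoxymethoxy)-3-(3-methylbut-3-en-1-yl)phenyl]-7-(triisopropylsilyloxy)chroman-8-ol A3.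
- In its favour: three bonds and a whole ring form in one step, and the C5, C7 and C8 oxygens of A3 arrive differentiated. Because C4 of A4 is at the alcohol level, C2 has no retro-oxa-Michael pathway during the annulation.
- Against it here: the chromium of A4 is used in a stoichiometric amount and the siloxyalkyne A5 is labile. The regiochemistry of insertion of a heteroatom-substituted alkyne such as A5 is electronically biased and may not be the one needed. A second stereocentre at C4 has to be set in A4 and later destroyed by oxidation. The C5 methyl ether of A3 needs a Lewis-acid cleavage in the presence of the alkene. A3 is an easily oxidised hydroquinone monoether.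
- Comparison: on bonds formed per step and on the safety of C2 during ring construction this plan is better. It also rests on a well-studied reaction, which is a further point in its favour. On step economy it is worse, because five or more adjustments follow A3 against three after the chosen key step.

Alternative 3: The cut is the C4–C4a bond. In the forward step (3S)-3-[4-(allyloxycarbonyloxy)-3-(3-methylbut-3-en-1-yl)phenyl]-3-[2,3,5-tris(allyloxy)phenoxy]propanoic acid A7 would be converted into (3S)-3-[4-(allyloxycarbonyloxy)-3-(3-methylbut-3-en-1-yl)phenyl]-3-[2,3,5-tris(allyloxy)phenoxy]propanoyl chloride A8. SnCl4 at low temperature would then acylate the only free ortho position of the aryloxy ring to give allyl 2-(3-methylbut-3-en-1-yl)-4-[(2S)-5,7,8-tris(allyloxy)-4-oxochroman-2-yl]phenyl carbonate A6.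
- In its favour: the reaction class is established. All ring A oxygens are present in A7 from the start and the regiochemistry is enforced by the tether. The allyl groups of A6 come off under neutral conditions with the zerovalent palladium complex Pd(PPh3)4.
- Against it here: the C2–O1 ether of A7 must first be made by an invertive etherification of a benzylic alcohol with a hindered phenol. Under the Lewis acid the benzylic aryl ether of A8 can ionise or the acyl chloride can eliminate the phenoxide, either of which costs the stereocentre. SnCl4 is also a threat to the alkene and the allyl ethers. The tetraoxygenated phenol needs its own synthesis.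
- Comparison: on precedent and on the mildness of the final deprotection of A6 this plan is better than the chosen one. On regiocontrol it is equal. On the integrity of C2 during ring closure and on bonds formed in the key step (one against two) the chosen plan should be better. Overall step counts are expected to be similar.

Key step: step 9

Assumption: RuCl[(S,S)-TsDPEN](p-cymene) is taken to reduce the aryl β-keto ester 15 with the facial sense established for aryl alkyl ketones, which corresponds to (S)-16; if the sense were reversed, the (R,R)-complex would be used.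

## Route

Step 1
Reactants: 1 phloroglucinol (benzene-1,3,5-triol)
Product: 2 3,5-bis(methoxymethoxy)phenol
Conditions: MOMCl (2.1 equiv), i-Pr2NEt, DMF, 0 °C → rt; tris-ether removed by extraction of the phenols into aq. NaOH, then chromatography
Reagents that add atoms: chloromethyl methyl ether, COCCl
Why: O-alkylation of a symmetrical triphenol with a hard alkylating agent; the double protection is statistical but is run on a commodity material, and the neutral tris-ether and the more polar mono-ether are separable.

Step 2
Reactants: 2 3,5-bis(methoxymethoxy)phenol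
Product: 3 3,5-bis(methoxymethoxy)phenyl N-isopropylcarbamate
Conditions: i-PrNCO, Et3N (cat.), CH2Cl2, rt
Reagents that add atoms: isopropyl isocyanate, CC(C)N=C=O
Why: Base-catalysed addition of a phenol to an isocyanate; the secondary carbamate is chosen because it can later be removed by mild base.

Step 3
Reactants: 3 3,5-bis(methoxymethoxy)phenyl N-isopropylcarbamate
Product: 7 3,5-bis(methoxymethoxy)-2-(trimethylsilyl)phenyl N-isopropylcarbamate, via N-silyl carbamate 4 (not isolated), via aryllithium 5 (not isolated), via bis-silyl carbamate 6 (not isolated)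
Conditions: TBSOTf, TMEDA, Et2O, 0 °C → rt; n-BuLi, TMEDA, −78 °C; Me3SiCl, −78 °C → rt; cold 10% aq. citric acid
Reagents that add atoms: chlorotrimethylsilane, C[Si](C)(C)Cl
Why: Directed ortho-metalation: N-silylation masks the N–H, the carbamate (the strongest director on the ring) guides lithiation to C2 between itself and one acetal in preference to C4 between the two weaker acetal directors, and the silyl quench at −78 °C precedes any anionic Fries shift; the N–Si bond hydrolyses on work-up.

Step 4
Reactants: 7 3,5-bis(methoxymethoxy)-2-(trimethylsilyl)phenyl N-isopropylcarbamate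
Product: 9 3,5-bis(methoxymethoxy)-2-(trimethylsilyl)phenyl trifluoromethanesulfonate, via silylphenol 8 (not isolated)
Conditions: DBU, Et2NH, MeCN, 40 °C; then PhNTf2, rt
Reagents that add atoms: N-phenylbis(trifluoromethanesulfonimide), O=S(=O)(N(c1ccccc1)S(=O)(=O)C(F)(F)F)C(F)(F)F
Why: E1cB cleavage of the secondary carbamate (the isocyanate is trapped by Et2NH as a urea) followed by O-triflation of the phenoxide in the same flask; the acetals and the aryl–silicon bond are inert to these conditions.

Step 5
Reactants: 10 1-(3-bromo-4-hydroxyphenyl)ethanone
Product: 11 1-[3-bromo-4-(methoxymethoxy)phenyl]ethanone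
Conditions: MOMCl, i-Pr2NEt, CH2Cl2, 0 °C → rt
Reagents that add atoms: chloromethyl methyl ether, COCCl
Why: O-alkylation of an acidic para-acylphenol; the acetal removes the proton that would destroy the organozinc in the next step.

Step 6
Reactants: 11 1-[3-bromo-4-(methoxymethoxy)phenyl]ethanone; 12 4-bromo-2-methylbut-1-ene
Product: 14 1-[4-(methoxymethoxy)-3-(3-methylbut-3-en-1-yl)phenyl]ethanone, via alkylzinc bromide 13 (not isolated)
Conditions: 12, Zn dust (activated), LiCl, THF, 50 °C; then 11, Pd(OAc)2 (2 mol %), SPhos (4 mol %), THF, rt → 40 °C
Reagents that add atoms: none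
Why: LiCl-assisted zinc insertion into the primary bromide, then Negishi coupling with the aryl bromide; alkylzinc halides do not add to aryl ketones, and the bulky biarylphosphine favours reductive elimination over β-hydride elimination.

Step 7
Reactants: 14 1-[4-(methoxymethoxy)-3-(3-methylbut-3-en-1-yl)phenyl]ethanone
Product: 15 methyl 3-[4-(methoxymethoxy)-3-(3-methylbut-3-en-1-yl)phenyl]-3-oxopropanoate
Conditions: NaH, (MeO)2CO, THF, reflux; AcOH, 0 °C
Reagents that add atoms: dimethyl carbonate, COC(=O)OC
Why: Crossed Claisen condensation of the methyl ketone enolate with a non-enolisable carbonate, driven to completion by deprotonation of the β-keto ester; the alkene and acetal are inert to NaH.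

Step 8
Reactants: 15 methyl 3-[4-(methoxymethoxy)-3-(3-methylbut-3-en-1-yl)phenyl]-3-oxopropanoate
Product: 16 methyl (3S)-3-hydroxy-3-[4-(methoxymethoxy)-3-(3-methylbut-3-en-1-yl)phenyl]propanoate
Conditions: RuCl[(S,S)-TsDPEN](p-cymene) (1 mol %), HCO2H/Et3N (5:2), DMF, 30 °C
Reagents that add atoms: none
Why: Noyori-type asymmetric transfer hydrogenation; hydride and proton are delivered in an outer-sphere transition state in which the CH/π contact between the p-cymene ligand and the aryl group of the ketone selects the face that gives the S carbinol, and the catalyst does not reduce the isolated alkene or the ester.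

Step 9
Reactants: 16 methyl (3S)-3-hydroxy-3-[4-(methoxymethoxy)-3-(3-methylbut-3-en-1-yl)phenyl]propanoate; 9 3,5-bis(methoxymethoxy)-2-(trimethylsilyl)phenyl trifluoromethanesulfonate
Product: 19 (2S)-5,7-bis(methoxymethoxy)-2-[4-(methoxymethoxy)-3-(3-methylbut-3-en-1-yl)phenyl]chroman-4-one, via trimethylsilyl ether 17 (not isolated), via aryne 18 (not isolated)
Conditions: (Me3Si)2NH, Me3SiCl (cat.), THF, rt, then evaporation with toluene; 9 (1.5 equiv), CsF, 18-crown-6, THF, 0 °C → rt; pH 6 phosphate buffer quench at 0 °C
Reagents that add atoms: none
Why: Proposed new method: the hydroxyl of 16 is first converted into silyl ether 17 so that no O–H proton is present; fluoride then unmasks the caesium alkoxide and, by attack at the aryl silicon of 9 with loss of triflate, releases aryne 18. The alkoxide adds in the plane of the strained triple bond at C8a, the aryne carbon remote from the C5 acetal oxygen, because the carbanion then develops at C4a, where the adjacent C5–O bond stabilises it inductively, while C8 carries only hydrogen and exerts no opposing effect. The C4a anion attacks the ester carbonyl in a 6-exo-trig closure of ring C and the tetrahedral intermediate loses methoxide to give the ketone; the methoxide is taken up by silicon (fluorotrimethylsilane or unreacted 17) as methoxytrimethylsilane, so no alkoxide base accumulates beside the base-sensitive product. The closest known reaction type is the fluoride-induced annulation of arynes with salicylate esters to xanthones, in which O-arylation of an aryloxide is followed by acyl capture of the aryl anion; the new element is a secondary aliphatic alkoxide as the oxygen nucleophile. No stereocentre is created: the C2–O bond of 16 is never broken, so the S configuration is carried over, provided the product is kept from base, hence the low temperature and the buffered quench. The selectivities required are regioselective addition to the unsymmetrical aryne, secured by the C5 alkoxy group, and acylation of the aryl anion in preference to its protonation, secured by the absence of an O–H group and by THF in place of a C–H acidic solvent.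

Step 10
Reactants: 19 (2S)-5,7-bis(methoxymethoxy)-2-[4-(methoxymethoxy)-3-(3-methylbut-3-en-1-yl)phenyl]chroman-4-one
Product: 20 (2S)-5-hydroxy-7-(methoxymethoxy)-2-[4-(methoxymethoxy)-3-(3-methylbut-3-en-1-yl)phenyl]chroman-4-one
Conditions: MgBr2·OEt2 (3 equiv), Et2O/toluene, 0 °C → rt; pH 6 buffer
Reagents that add atoms: none
Why: Chelation-controlled Lewis-acid cleavage of an acetal: magnesium is held between the C4 carbonyl and the C5 acetal oxygen in a six-membered chelate, bromide opens only that acetal, and the C7 and C4' acetals, which cannot chelate, should remain.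

Step 11
Reactants: 20 (2S)-5-hydroxy-7-(methoxymethoxy)-2-[4-(methoxymethoxy)-3-(3-methylbut-3-en-1-yl)phenyl]chroman-4-one
Product: 22 (2S)-5,8-dihydroxy-7-(methoxymethoxy)-2-[4-(methoxymethoxy)-3-(3-methylbut-3-en-1-yl)phenyl]chroman-4-one, via quinone 21 (not isolated)
Conditions: (KSO3)2NO (2.5 equiv), KH2PO4 buffer (pH 6), acetone/H2O, 0 °C; then Na2S2O4, EtOAc/H2O, 0 °C
Reagents that add atoms: potassium nitrosodisulfonate, [K+].[K+].[O]N(S(=O)(=O)[O-])S(=O)(=O)[O-]
Why: Teuber oxidation: the nitroxyl radical abstracts hydrogen from the only free phenol, a second radical couples at the unsubstituted para carbon C8, and loss of imidodisulfonate gives the 5,8-quinone, which dithionite reduces at once to the hydroquinone. The para rule fixes the regiochemistry, and the cold, slightly acidic, telescoped procedure limits ring opening at C2 while the quinone exists.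

Step 12
Reactants: 22 (2S)-5,8-dihydroxy-7-(methoxymethoxy)-2-[4-(methoxymethoxy)-3-(3-methylbut-3-en-1-yl)phenyl]chroman-4-one
Product: 23 (2S)-5,7,8-trihydroxy-2-[4-hydroxy-3-(3-methylbut-3-en-1-yl)phenyl]chroman-4-one
Conditions: ZnBr2, n-PrSH, CH2Cl2, 0 °C, argon; pH 6 buffer work-up, degassed solvents
Reagents that add atoms: none
Why: Lewis-acid activation of the two aryl formaldehyde acetals with capture of the methoxymethyl cation by the soft thiol; no strong Brønsted acid is present to protonate the 1,1-disubstituted alkene, and the thiol keeps the hydroxyhydroquinone reduced.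

## Compound list

1 | phloroglucinol (benzene-1,3,5-triol) | Oc1cc(O)cc(O)c1 | starting material
2 | 3,5-bis(methoxymethoxy)phenol | COCOc1cc(O)cc(OCOC)c1 | intermediate
3 | 3,5-bis(methoxymethoxy)phenyl N-isopropylcarbamate | CC(C)NC(=O)Oc1cc(OCOC)cc(OCOC)c1 | intermediate
4 | 3,5-bis(methoxymethoxy)phenyl N-(tert-butyldimethylsilyl)-N-isopropylcarbamate | CC(C)N(C(=O)Oc1cc(OCOC)cc(OCOC)c1)[Si](C)(C)C(C)(C)C | intermediate
5 | [2-{[(tert-butyldimethylsilyl)(propan-2-yl)carbamoyl]oxy}-4,6-bis(methoxymethoxy)phenyl]lithium | [Li]c1c(OCOC)cc(OCOC)cc1OC(=O)N(C(C)C)[Si](C)(C)C(C)(C)C | intermediate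
6 | 3,5-bis(methoxymethoxy)-2-(trimethylsilyl)phenyl N-(tert-butyldimethylsilyl)-N-isopropylcarbamate | CC(C)N(C(=O)Oc1cc(OCOC)cc(OCOC)c1[Si](C)(C)C)[Si](C)(C)C(C)(C)C | intermediate
7 | 3,5-bis(methoxymethoxy)-2-(trimethylsilyl)phenyl N-isopropylcarbamate | CC(C)NC(=O)Oc1cc(OCOC)cc(OCOC)c1[Si](C)(C)C | intermediate
8 | 3,5-bis(methoxymethoxy)-2-(trimethylsilyl)phenol | COCOc1cc(O)c([Si](C)(C)C)c(OCOC)c1 | intermediate
9 | 3,5-bis(methoxymethoxy)-2-(trimethylsilyl)phenyl trifluoromethanesulfonate | COCOc1cc(OCOC)c([Si](C)(C)C)c(OS(=O)(=O)C(F)(F)F)c1 | intermediate
10 | 1-(3-bromo-4-hydroxyphenyl)ethanone | CC(=O)c1ccc(O)c(Br)c1 | starting material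
11 | 1-[3-bromo-4-(methoxymethoxy)phenyl]ethanone | CC(=O)c1ccc(OCOC)c(Br)c1 | intermediate
12 | 4-bromo-2-methylbut-1-ene | C=C(C)CCBr | starting material
13 | (3-methylbut-3-en-1-yl)zinc bromide | C=C(C)CC[Zn]Br | intermediate
14 | 1-[4-(methoxymethoxy)-3-(3-methylbut-3-en-1-yl)phenyl]ethanone | C=C(C)CCc1cc(C(C)=O)ccc1OCOC | intermediate
15 | methyl 3-[4-(methoxymethoxy)-3-(3-methylbut-3-en-1-yl)phenyl]-3-oxopropanoate | C=C(C)CCc1cc(C(=O)CC(=O)OC)ccc1OCOC | intermediate
16 | methyl (3S)-3-hydroxy-3-[4-(methoxymethoxy)-3-(3-methylbut-3-en-1-yl)phenyl]propanoate | C=C(C)CCc1cc([C@@H](O)CC(=O)OC)ccc1OCOC | intermediate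
17 | methyl (3S)-3-[4-(methoxymethoxy)-3-(3-methylbut-3-en-1-yl)phenyl]-3-(trimethylsilyloxy)propanoate | C=C(C)CCc1cc([C@@H](O[Si](C)(C)C)CC(=O)OC)ccc1OCOC | intermediate
18 | 3,5-bis(methoxymethoxy)benzyne (1,2-didehydro-3,5-bis(methoxymethoxy)benzene) | COCOC1=CC#CC(OCOC)=C1 | intermediate
19 | (2S)-5,7-bis(methoxymethoxy)-2-[4-(methoxymethoxy)-3-(3-methylbut-3-en-1-yl)phenyl]chroman-4-one | C=C(C)CCc1cc([C@@H]2CC(=O)c3c(OCOC)cc(OCOC)cc3O2)ccc1OCOC | intermediate
20 | (2S)-5-hydroxy-7-(methoxymethoxy)-2-[4-(methoxymethoxy)-3-(3-methylbut-3-en-1-yl)phenyl]chroman-4-one | C=C(C)CCc1cc([C@@H]2CC(=O)c3c(O)cc(OCOC)cc3O2)ccc1OCOC | intermediate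
21 | (2S)-7-(methoxymethoxy)-2-[4-(methoxymethoxy)-3-(3-methylbut-3-en-1-yl)phenyl]-2,3-dihydro-4H-chromene-4,5,8-trione | C=C(C)CCc1cc([C@@H]2CC(=O)C3=C(O2)C(=O)C(OCOC)=CC3=O)ccc1OCOC | intermediate
22 | (2S)-5,8-dihydroxy-7-(methoxymethoxy)-2-[4-(methoxymethoxy)-3-(3-methylbut-3-en-1-yl)phenyl]chroman-4-one | C=C(C)CCc1cc([C@@H]2CC(=O)c3c(O)cc(OCOC)c(O)c3O2)ccc1OCOC | intermediate
23 | (2S)-5,7,8-trihydroxy-2-[4-hydroxy-3-(3-methylbut-3-en-1-yl)phenyl]chroman-4-one | C=C(C)CCc1cc([C@@H]2CC(=O)c3c(O)cc(O)c(O)c3O2)ccc1O | target

## Step count and least certain steps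

Total: 12 steps. Longest linear sequence: 8 steps, from 10 to 23 through steps 5 to 12; the branch from 1 through steps 1 to 4 and 9 to 12 is equally long.

Step 9 (key step). The most likely failures are premature protonation of the C4a aryl anion before it reaches the ester, retro-aldol fragmentation or β-elimination of the free alkoxide before it meets the aryne, ring opening of the product by residual alkoxide with erosion of the configuration at C2, and an ene reaction of the aryne with the side-chain alkene. All follow from the fact that an aliphatic alkoxide is more basic and less persistent than the aryloxides for which this annulation type is known. The fallback uses known chemistry, sets out from 15 and from 1 and comes back to the route at 19. 15 would be reduced with RuCl[(R,R)-TsDPEN](p-cymene) to methyl (3R)-3-hydroxy-3-[4-(methoxymethoxy)-3-(3-methylbut-3-en-1-yl)phenyl]propanoate F1, which MeNH(OMe)·HCl and i-PrMgCl would convert into (3R)-3-hydroxy-N-methoxy-N-methyl-3-[4-(methoxymethoxy)-3-(3-methylbut-3-en-1-yl)phenyl]propanamide F2. In parallel, 1 would be fully etherified with excess MOMCl and i-Pr2NEt to 1,3,5-tris(methoxymethoxy)benzene F3, which n-BuLi lithiates between two acetal oxygens to 2,4,6-tris(methoxymethoxy)phenyllithium F4. F4 in excess, the first equivalent serving to deprotonate the hydroxyl, should add to F2 to give (3R)-3-hydroxy-3-[4-(methoxymethoxy)-3-(3-methylbut-3-en-1-yl)phenyl]-1-[2,4,6-tris(methoxymethoxy)phenyl]propan-1-one F5. MgBr2·OEt2 should remove one of the two ketone-flanking acetals by chelation to give (3R)-3-hydroxy-1-[2-hydroxy-4,6-bis(methoxymethoxy)phenyl]-3-[4-(methoxymethoxy)-3-(3-methylbut-3-en-1-yl)phenyl]propan-1-one F6. An intramolecular Mitsunobu etherification (PPh3, DIAD, THF, 0 °C) would then close ring C with inversion at the carbinol carbon and deliver 19.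

Step 11. The chelated, acyl-deactivated C5 phenol may be slow to give up its hydrogen atom to the nitroxyl radical. While the quinone stage lasts, O1 is a vinylogous carboxylate leaving group, so retro-oxa-Michael opening could erode C2, and the C7 acetal is easily hydrolysed at that oxidation level. The fallback avoids any quinone, sets out from 19 and comes back to the route at 23. One equivalent of N-iodosuccinimide in DMF at −20 °C in the dark is expected to iodinate the strongly activated ring A at C8, the usual site for fully O-alkylated 5,7-dioxygenated chromanones, faster than it attacks the alkene, giving (2S)-8-iodo-5,7-bis(methoxymethoxy)-2-[4-(methoxymethoxy)-3-(3-methylbut-3-en-1-yl)phenyl]chroman-4-one F7. Borylation (Pd(OAc)2, SPhos, pinacolborane, Et3N) would give (2S)-5,7-bis(methoxymethoxy)-2-[4-(methoxymethoxy)-3-(3-methylbut-3-en-1-yl)phenyl]-8-(4,4,5,5-tetramethyl-1,3,2-dioxaborolan-2-yl)chroman-4-one F8, and oxidation with NaBO3·4H2O in THF/H2O would give (2S)-8-hydroxy-5,7-bis(methoxymethoxy)-2-[4-(methoxymethoxy)-3-(3-methylbut-3-en-1-yl)phenyl]chroman-4-one F9. The conditions of step 12 would then remove all three acetals to reach 23.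

Step 12. Adventitious acid could protonate the alkene, followed by closure of the neighbouring phenol onto the tertiary cation or by addition of thiol or bromide. Air oxidation of the hydroxyhydroquinone and chalcone-mediated isomerisation during work-up are the other concerns. The fallback replaces acetal cleavage by silyl exchange, sets out from 22 and comes back to the route at 23. Me3SiOTf with 2,2'-bipyridyl in MeCN at 0 °C should convert the aryl acetals and the free hydroxyls into silyl ethers, giving (2S)-5,7,8-tris(trimethylsilyloxy)-2-[3-(3-methylbut-3-en-1-yl)-4-(trimethylsilyloxy)phenyl]chroman-4-one F10. Brief treatment with water or aqueous methanol at neutral pH would then hydrolyse it to 23.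

Step 10. The acetal cleavage may not stop at C5 but also remove the C7 or C4' acetal, or it may stall, because the discrimination rests only on chelation. The fallback gives up selective cleavage, sets out from 19 and comes back to the route at 20. All three acetals would be removed with ZnBr2 and n-PrSH to give (2S)-5,7-dihydroxy-2-[4-hydroxy-3-(3-methylbut-3-en-1-yl)phenyl]chroman-4-one F11. MOMCl (2.1 equiv) and i-Pr2NEt in CH2Cl2 should then re-etherify the C7 and C4' phenols, while the hydrogen-bonded C5 hydroxyl is too weak a nucleophile to react, giving 20.

## Further compounds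

F1 | step 9 | methyl (3R)-3-hydroxy-3-[4-(methoxymethoxy)-3-(3-methylbut-3-en-1-yl)phenyl]propanoate | C=C(C)CCc1cc([C@H](O)CC(=O)OC)ccc1OCOC
F2 | step 9 | (3R)-3-hydroxy-N-methoxy-N-methyl-3-[4-(methoxymethoxy)-3-(3-methylbut-3-en-1-yl)phenyl]propanamide | C=C(C)CCc1cc([C@H](O)CC(=O)N(C)OC)ccc1OCOC
F3 | step 9 | 1,3,5-tris(methoxymethoxy)benzene | COCOc1cc(OCOC)cc(OCOC)c1
F4 | step 9 | 2,4,6-tris(methoxymethoxy)phenyllithium | [Li]c1c(OCOC)cc(OCOC)cc1OCOC
F5 | step 9 | (3R)-3-hydroxy-3-[4-(methoxymethoxy)-3-(3-methylbut-3-en-1-yl)phenyl]-1-[2,4,6-tris(methoxymethoxy)phenyl]propan-1-one | C=C(C)CCc1cc([C@H](O)CC(=O)c2c(OCOC)cc(OCOC)cc2OCOC)ccc1OCOC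
F6 | step 9 | (3R)-3-hydroxy-1-[2-hydroxy-4,6-bis(methoxymethoxy)phenyl]-3-[4-(methoxymethoxy)-3-(3-methylbut-3-en-1-yl)phenyl]propan-1-one | C=C(C)CCc1cc([C@H](O)CC(=O)c2c(O)cc(OCOC)cc2OCOC)ccc1OCOC
F7 | step 11 | (2S)-8-iodo-5,7-bis(methoxymethoxy)-2-[4-(methoxymethoxy)-3-(3-methylbut-3-en-1-yl)phenyl]chroman-4-one | C=C(C)CCc1cc([C@@H]2CC(=O)c3c(OCOC)cc(OCOC)c(I)c3O2)ccc1OCOC
F8 | step 11 | (2S)-5,7-bis(methoxymethoxy)-2-[4-(methoxymethoxy)-3-(3-methylbut-3-en-1-yl)phenyl]-8-(4,4,5,5-tetramethyl-1,3,2-dioxaborolan-2-yl)chroman-4-one | C=C(C)CCc1cc([C@@H]2CC(=O)c3c(OCOC)cc(OCOC)c(B4OC(C)(C)C(C)(C)O4)c3O2)ccc1OCOC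
F9 | step 11 | (2S)-8-hydroxy-5,7-bis(methoxymethoxy)-2-[4-(methoxymethoxy)-3-(3-methylbut-3-en-1-yl)phenyl]chroman-4-one | C=C(C)CCc1cc([C@@H]2CC(=O)c3c(OCOC)cc(OCOC)c(O)c3O2)ccc1OCOC
F10 | step 12 | (2S)-5,7,8-tris(trimethylsilyloxy)-2-[3-(3-methylbut-3-en-1-yl)-4-(trimethylsilyloxy)phenyl]chroman-4-one | C=C(C)CCc1cc([C@@H]2CC(=O)c3c(O[Si](C)(C)C)cc(O[Si](C)(C)C)c(O[Si](C)(C)C)c3O2)ccc1O[Si](C)(C)C
F11 | step 10 | (2S)-5,7-dihydroxy-2-[4-hydroxy-3-(3-methylbut-3-en-1-yl)phenyl]chroman-4-one | C=C(C)CCc1cc([C@@H]2CC(=O)c3c(O)cc(O)cc3O2)ccc1O
A1 | alternative 1 | (2S)-5,7-dihydroxy-8-(methoxymethoxy)-2-[4-(methoxymethoxy)-3-(3-methylbut-3-en-1-yl)phenyl]chroman-4-one | C=C(C)CCc1cc([C@@H]2CC(=O)c3c(O)cc(O)c(OCOC)c3O2)ccc1OCOC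
A2 | alternative 1 | (2S)-6-[(2,2-dimethyl-4-oxo-4H-1,3-dioxin-6-yl)(methoxymethoxy)methyl]-2-[4-(methoxymethoxy)-3-(3-methylbut-3-en-1-yl)phenyl]-2,3-dihydro-4H-pyran-4-one | C=C(C)CCc1cc([C@@H]2CC(=O)C=C(C(OCOC)C3=CC(=O)OC(C)(C)O3)O2)ccc1OCOC
A3 | alternative 2 | (2S,4-cis)-4-(tert-butyldimethylsilyloxy)-5-methoxy-2-[4-(methoxymethoxy)-3-(3-methylbut-3-en-1-yl)phenyl]-7-(triisopropylsilyloxy)chroman-8-ol | C=C(C)CCc1cc([C@@H]2C[C@H](O[Si](C)(C)C(C)(C)C)c3c(OC)cc(O[Si](C(C)C)(C(C)C)C(C)C)c(O)c3O2)ccc1OCOC
A4 | alternative 2 | pentacarbonyl{methoxy[(2S,4-cis)-4-(tert-butyldimethylsilyloxy)-2-[4-(methoxymethoxy)-3-(3-methylbut-3-en-1-yl)phenyl]-3,4-dihydro-2H-pyran-5-yl]methylidene}chromium | C=C(C)CCc1cc([C@@H]2C[C@H](O[Si](C)(C)C(C)(C)C)C(C(OC)=[Cr](=C=O)(=C=O)(=C=O)(=C=O)=C=O)=CO2)ccc1OCOC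
A5 | alternative 2 | (triisopropylsilyloxy)ethyne | C#CO[Si](C(C)C)(C(C)C)C(C)C
A6 | alternative 3 | allyl 2-(3-methylbut-3-en-1-yl)-4-[(2S)-5,7,8-tris(allyloxy)-4-oxochroman-2-yl]phenyl carbonate | C=C(C)CCc1cc([C@@H]2CC(=O)c3c(OCC=C)cc(OCC=C)c(OCC=C)c3O2)ccc1OC(=O)OCC=C
A7 | alternative 3 | (3S)-3-[4-(allyloxycarbonyloxy)-3-(3-methylbut-3-en-1-yl)phenyl]-3-[2,3,5-tris(allyloxy)phenoxy]propanoic acid | C=C(C)CCc1cc([C@H](CC(=O)O)Oc2cc(OCC=C)cc(OCC=C)c2OCC=C)ccc1OC(=O)OCC=C
A8 | alternative 3 | (3S)-3-[4-(allyloxycarbonyloxy)-3-(3-methylbut-3-en-1-yl)phenyl]-3-[2,3,5-tris(allyloxy)phenoxy]propanoyl chloride | C=C(C)CCc1cc([C@H](CC(=O)Cl)Oc2cc(OCC=C)cc(OCC=C)c2OCC=C)ccc1OC(=O)OCC=C
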